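## Retrosynthetic overview

1. Ring C is opened last-to-first: C2 is removed as a one-carbon unit (DMF dimethyl acetal) and the O1–C2 bond is cut, giving a 2-hydroxydeoxybenzoin; the prenyl group is then taken off the C7 oxygen.
2. Ring A is the key disconnection: C5–C6 and C4a–C8a are cut in a (4+2) sense, giving a 1,1,2,3-tetraoxygenated butadiene and a terminal ynone that already carries C4, C3 and ring B.
3. The feature the plan rests on: ring A has three neighbouring, mutually different oxygens at C8a (ring oxygen O1), C8 (methyl ether) and C7 (prenyl ether), directly beside C4a with its C4 carbonyl. This 1-acyl-2,3,4-trioxygenated benzene is the aromatised adduct of such a diene and ynone, and the three oxygens leave the cycloaddition already told apart.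
4. The diene comes from methyl acetoacetate (diazo transfer, O–H insertion into methanol, two silylations); the ynone comes from 4-methoxyphenylacetic acid (Weinreb amide, ethynyl Grignard reagent).
5. Ring order: ring B is bought, ring A is built in the cycloaddition, ring C is closed in the final step.

Key step: step 7

Assumption: the target is achiral. The double-bond geometry of 4, 5, 6 and 18 is not controlled and does not matter, because these sp2 carbons all end up in aromatic rings; where a geometry is written, one isomer is drawn.

## Route

Step 1
Reactants: 1 methyl acetoacetate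
Product: 2 methyl 2-diazo-3-oxobutanoate
Conditions: p-ABSA, Et3N, MeCN, 0 °C to rt
Reagents that add atoms: 4-acetamidobenzenesulfonyl azide (p-ABSA), CC(=O)Nc1ccc(cc1)S(=O)(=O)N=[N+]=[N-]
Why: Regitz diazo transfer to the doubly activated methylene of a β-keto ester is a standard reaction under these mild basic conditions, and the ester and ketone are untouched.

Step 2
Reactants: 2 methyl 2-diazo-3-oxobutanoate
Product: 3 methyl 2-methoxy-3-oxobutanoate (racemic, enolisable)
Conditions: Rh2(OAc)4 (1 mol %), MeOH (3 equiv), PhMe, 80 °C, slow addition of 2
Reagents that add atoms: methanol, CO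
Why: Carbenoid O–H insertion of a 2-diazo-3-oxo ester into a simple alcohol under Rh2(OAc)4 catalysis is a known reaction type that should outrun Wolff rearrangement, and it places the future C8 methoxy group on the carbon between the two carbonyls.

Step 3
Reactants: 3 methyl 2-methoxy-3-oxobutanoate
Product: 4 methyl 2-methoxy-3-(trimethylsilyloxy)but-2-enoate (mixture of geometric isomers)
Conditions: TMSCl, Et3N, PhMe, rt, 48 h; filtration and distillation under argon
Reagents that add atoms: chlorotrimethylsilane, C[Si](C)(C)Cl
Why: Soft enolisation of the β-keto ester with amine base and chlorosilane gives the silyl enol ether of the ketone carbonyl, the standard first stage in making 1-alkoxy-1,3-bis(silyloxy)butadienes; the C2 methoxy group is a spectator.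

Step 4
Reactants: 4 methyl 2-methoxy-3-(trimethylsilyloxy)but-2-enoate
Product: 6 1,2-dimethoxy-1,3-bis(trimethylsilyloxy)buta-1,3-diene (one geometric isomer drawn), via lithium dienolate 5 (not isolated)
Conditions: LiN(iPr)2 (LDA), THF, −78 °C; TMSCl, −78 °C to rt; non-aqueous work-up (evaporation, hexane, filtration under argon), used crude
Reagents that add atoms: chlorotrimethylsilane, C[Si](C)(C)Cl
Why: Kinetic deprotonation of the C4 methyl group of the vinylogous ester gives the cross-conjugated dienolate 5, which is silylated on the ester oxygen; this enolate O-silylation is the standard second stage for this diene class.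

Step 5
Reactants: 7 4-methoxyphenylacetic acid
Product: 9 N-methoxy-2-(4-methoxyphenyl)-N-methylacetamide, via acyl imidazole 8 (not isolated)
Conditions: CDI, CH2Cl2, rt; then MeNHOMe·HCl, rt
Reagents that add atoms: N,O-dimethylhydroxylamine hydrochloride, CNOC.Cl
Why: Amide coupling through an acyl imidazole: CDI converts the acid into 8 with loss of CO2 and imidazole, and the amine hydrochloride then displaces imidazole to give the Weinreb amide.

Step 6
Reactants: 9 N-methoxy-2-(4-methoxyphenyl)-N-methylacetamide; 10 ethynylmagnesium bromide
Product: 12 1-(4-methoxyphenyl)but-3-yn-2-one, via magnesium hemiaminal chelate 11 (not isolated)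
Conditions: HC≡CMgBr (1.5 equiv), THF, 0 °C; inverse quench into cold 1 M HCl, 0 °C; used promptly
Reagents that add atoms: none
Why: Weinreb ketone synthesis: the weakly basic alkynyl Grignard reagent adds once to give chelate 11, which survives until the quench, and pouring the mixture into cold acid protonates the released N,O-dimethylhydroxylamine before it can add to the new ynone in conjugate fashion.

Step 7
Reactants: 6 1,2-dimethoxy-1,3-bis(trimethylsilyloxy)buta-1,3-diene; 12 1-(4-methoxyphenyl)but-3-yn-2-one
Product: 15 1-(2,4-dihydroxy-3-methoxyphenyl)-2-(4-methoxyphenyl)ethan-1-one, via cyclohexadiene cycloadduct 13 (not isolated), via bis(trimethylsilyl) ether 14 (not isolated)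
Conditions: 6 (1.5 equiv), PhMe, 0 °C to rt; then 1 M HCl, THF, rt
Reagents that add atoms: none
Why: This is a thermal Diels–Alder reaction of an electron-rich 1-alkoxy-1,3-bis(silyloxy)butadiene with an acetylenic ketone, a known route to acylresorcinols, applied here to a diene that carries one further methoxy group. The closure is an asynchronous (4+2) cycloaddition: the unsubstituted CH2 end of 6 (future C6), which receives electron density from both the ketene acetal and the neighbouring silyloxy group, bonds first to the terminal alkyne carbon of 12 (future C5), and the ketene acetal carbon (future C8a) then closes on the acyl-bearing carbon (future C4a), so ring A forms as a six-membered carbocycle from two components. Adduct 13 is a cyclohexa-1,4-diene with a mixed methyl silyl ketal at C8a and a CH2 group at C6, so 1,4-loss of methanol gives arene 14 and dilute acid then cleaves both O–Si bonds. No stereocentre has to be controlled, because the ketal carbon of 13 is racemic and becomes aromatic. The selectivity required is the orientation that puts C8a beside the acyl carbon; it should be secured by the joint donor effect of the C8a and C7 oxygens toward C6 and by the absence of substituents at both termini that bond first, which together outweigh the opposite polarisation by the C8 methoxy group. The three oxygens emerge differentiated: C8 as its methyl ether, C8a hydrogen-bonded to the ketone, and C7 as a free phenol.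

Step 8
Reactants: 15 1-(2,4-dihydroxy-3-methoxyphenyl)-2-(4-methoxyphenyl)ethan-1-one; 16 prenyl bromide (1-bromo-3-methylbut-2-ene)
Product: 17 1-[2-hydroxy-3-methoxy-4-(3-methylbut-2-enyloxy)phenyl]-2-(4-methoxyphenyl)ethan-1-one
Conditions: 16 (1.05 equiv), K2CO3 (1.2 equiv), acetone, rt to 40 °C
Reagents that add atoms: none
Why: Williamson ether synthesis: the hydroxyl ortho to the ketone (future O1) is held in a hydrogen bond and is far less acidic and nucleophilic than the para hydroxyl, so one equivalent of the primary allylic bromide and a weak base should alkylate only the future C7 oxygen by SN2.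

Step 9
Reactants: 17 1-[2-hydroxy-3-methoxy-4-(3-methylbut-2-enyloxy)phenyl]-2-(4-methoxyphenyl)ethan-1-one
Product: 19 8-methoxy-3-(4-methoxyphenyl)-7-(3-methylbut-2-enyloxy)-4H-chromen-4-one (CNP0310002.0), via enaminone 18 (not isolated)
Conditions: Me2NCH(OMe)2 (3 equiv), PhMe, 100 °C
Reagents that add atoms: N,N-dimethylformamide dimethyl acetal, COC(OC)N(C)C
Why: Enaminone route to isoflavones: the acetal condenses with the activated benzylic methylene to give 18, the ortho hydroxyl adds to its β-carbon in a 6-endo oxa-Michael closure and dimethylamine is lost, which forms ring C under non-acidic conditions that spare the prenyl ether.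

## Compound list

1 | methyl acetoacetate | COC(=O)CC(C)=O | starting material
2 | methyl 2-diazo-3-oxobutanoate | COC(=O)C(=[N+]=[N-])C(C)=O | intermediate
3 | methyl 2-methoxy-3-oxobutanoate (racemic) | COC(=O)C(OC)C(C)=O | intermediate
4 | methyl 2-methoxy-3-(trimethylsilyloxy)but-2-enoate (mixture of geometric isomers) | COC(=O)C(OC)=C(C)O[Si](C)(C)C | intermediate
5 | lithium dienolate of 4: lithium 1,2-dimethoxy-3-(trimethylsilyloxy)buta-1,3-dien-1-olate | C=C(O[Si](C)(C)C)C(OC)=C(OC)O[Li] | intermediate (not isolated)
6 | 1,2-dimethoxy-1,3-bis(trimethylsilyloxy)buta-1,3-diene (geometry not controlled, 1E isomer drawn) | C=C(O[Si](C)(C)C)/C(OC)=C(/OC)O[Si](C)(C)C | intermediate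
7 | 4-methoxyphenylacetic acid | COc1ccc(CC(=O)O)cc1 | starting material
8 | 1-(1H-imidazol-1-yl)-2-(4-methoxyphenyl)ethan-1-one | COc1ccc(CC(=O)n2ccnc2)cc1 | intermediate (not isolated)
9 | N-methoxy-2-(4-methoxyphenyl)-N-methylacetamide | COc1ccc(CC(=O)N(C)OC)cc1 | intermediate
10 | ethynylmagnesium bromide | C#C[Mg]Br | starting material
11 | bromomagnesium salt of the tetrahedral adduct, 2-[methoxy(methyl)amino]-1-(4-methoxyphenyl)but-3-yn-2-olate (racemic) | C#CC(Cc1ccc(OC)cc1)(O[Mg]Br)N(C)OC | intermediate (not isolated)
12 | 1-(4-methoxyphenyl)but-3-yn-2-one | C#CC(=O)Cc1ccc(OC)cc1 | intermediate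
13 | 1-[5,6-dimethoxy-4,6-bis(trimethylsilyloxy)cyclohexa-1,4-dien-1-yl]-2-(4-methoxyphenyl)ethan-1-one (racemic at the ketal carbon) | COc1ccc(CC(=O)C2=CCC(O[Si](C)(C)C)=C(OC)C2(OC)O[Si](C)(C)C)cc1 | intermediate (not isolated)
14 | 1-[3-methoxy-2,4-bis(trimethylsilyloxy)phenyl]-2-(4-methoxyphenyl)ethan-1-one | COc1ccc(CC(=O)c2ccc(O[Si](C)(C)C)c(OC)c2O[Si](C)(C)C)cc1 | intermediate (not isolated)
15 | 1-(2,4-dihydroxy-3-methoxyphenyl)-2-(4-methoxyphenyl)ethan-1-one | COc1ccc(CC(=O)c2ccc(O)c(OC)c2O)cc1 | intermediate
16 | prenyl bromide (1-bromo-3-methylbut-2-ene) | CC(C)=CCBr | starting material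
17 | 1-[2-hydroxy-3-methoxy-4-(3-methylbut-2-enyloxy)phenyl]-2-(4-methoxyphenyl)ethan-1-one | COc1ccc(CC(=O)c2ccc(OCC=C(C)C)c(OC)c2O)cc1 | intermediate
18 | (E)-3-(dimethylamino)-1-[2-hydroxy-3-methoxy-4-(3-methylbut-2-enyloxy)phenyl]-2-(4-methoxyphenyl)prop-2-en-1-one | COc1ccc(/C(=C\N(C)C)C(=O)c2ccc(OCC=C(C)C)c(OC)c2O)cc1 | intermediate (not isolated)
19 | 8-methoxy-3-(4-methoxyphenyl)-7-(3-methylbut-2-enyloxy)-4H-chromen-4-one | COc1ccc(-c2coc3c(OC)c(OCC=C(C)C)ccc3c2=O)cc1 | target

## Step count and risks

Total step count: 9. Longest linear sequence: 7 steps (steps 1, 2, 3, 4, 7, 8, 9); the ynone branch (steps 5, 6) joins at step 7.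

Steps most likely to fail:

Step 7. The diene may be hydrolysed, or may pass a silyl group to the enolisable ynone, faster than it cycloadds; the ynone may also oligomerise, so that ring A never closes or closes in low conversion. The fallback gives up the de novo construction of ring A and sets out from acid 7. A Friedel–Crafts acylation of commercial 2-methoxybenzene-1,3-diol with 7 in neat BF3·OEt2 at 80 to 90 °C should acylate the position ortho to one hydroxyl and para to the other. It comes back to the route at 15 directly, and no new compound is formed on the way (F0).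

Step 6. The liberated N,O-dimethylhydroxylamine may add in conjugate fashion to the terminal ynone during the quench; the Grignard reagent may deprotonate the benzylic CH2 instead of adding; the ynone may decompose on concentration. The fallback sets out from amide 9 and forms the ynone by oxidation, so that no amine is ever present with it. Reduction with iBu2AlH in THF at −78 °C should give 2-(4-methoxyphenyl)acetaldehyde F1, used crude at once. Addition of 10 in THF at −78 to 0 °C should give 1-(4-methoxyphenyl)but-3-yn-2-ol F2 (racemic; the carbinol centre is removed in the next operation). Dess–Martin periodinane with NaHCO3 in CH2Cl2 at 0 °C should then give the ynone, so the fallback comes back to the route at 12.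

Step 9. Ring closure may stall at the enaminone, or the acetal may methylate the chelated phenol and so remove the nucleophile needed for the O1–C2 bond; acid added to force closure would cleave the prenyl ether. The fallback inverts the order of the last two steps and sets out from 15. Treatment with DMF, BF3·OEt2 and MeSO2Cl at 60 to 80 °C, a strongly acidic one-carbon insertion that is tolerable while no prenyl ether is present, should give 7-hydroxy-8-methoxy-3-(4-methoxyphenyl)-4H-chromen-4-one F3. Alkylation of its only hydroxyl with 16 and K2CO3 in acetone then comes back to the route at 19.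

## Further compounds

F0 | step 7 | none | none
F1 | step 6 | 2-(4-methoxyphenyl)acetaldehyde | COc1ccc(CC=O)cc1
F2 | step 6 | 1-(4-methoxyphenyl)but-3-yn-2-ol (racemic) | C#CC(O)Cc1ccc(OC)cc1
F3 | step 9 | 7-hydroxy-8-methoxy-3-(4-methoxyphenyl)-4H-chromen-4-one | COc1ccc(-c2coc3c(OC)c(O)ccc3c2=O)cc1
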